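## The problem

The target is a 2,3-trans-3-methoxyflavanone. Ring A (5,6-dihydroxy-7-methoxy) is fused to the pyranone ring C, and ring B (2,3-dihydroxy-4-methoxyphenyl) is attached at C2. The only stereocentres are the adjacent C2 (R) and C3 (R). C3 lies α to the C4 ketone and can relax to the diequatorial trans arrangement once C2 is fixed, so C2 carries the absolute information and has no later correction. The β-aryloxy ketone of ring C opens to a chalcone under base, which would erase C2. The two catechol units oxidise readily in basic, aerated media, so the phenols must be released last and without base. Ring A must end with free hydroxyls at C5 and C6 beside a methyl ether at C7. O5 can be recognised through chelation to the peri C4 carbonyl, but O6 needs a protecting group of its own. The enabling feature is the substitution of C3: it carries one hydrogen, a methoxy group, the C4 acyl carbon and the C2 carbinol carbon. That is the pattern left when an acyl carbene carbon has taken up an alcohol and an aldehyde, so the C3–O and C2–C3 bonds can be formed in one event. The remaining ring bond, O1–C8a, is an aryl–oxygen bond that can be closed without touching C2.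

## Retrosynthesis

**Target 15 to flavanone 14 (three O–benzyl bonds and the O5–methyl bond).** The four phenols are unmasked in the last step from 14, which carries benzyl ethers at O6, O2′ and O3′ and a methyl ether at O5. A methyl group at O5 lets ring A come from a symmetric phenol. It is also the one methyl ether that a boron Lewis acid can single out, because it sits peri to the C4 carbonyl. The forward step must spare the methyl ethers at C3, C7 and C4′.

**Flavanone 14 to bromo aldol 13 (O1–C8a).** Cutting the aryl–oxygen bond is preferred to cutting O1–C2. A Mitsunobu or oxa-Michael closure would make the ring bond at the stereocentre itself, a benzylic carbon that the trialkoxy ring B stabilises strongly as a cation. A copper-mediated O-arylation of the C2 hydroxyl onto a C8a bromide leaves all four bonds at C2 intact, so the aldol configuration is carried over with retention. The precursor 13 is acyclic. The forward reaction must be faster than base-induced retro-aldol cleavage.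

**Aldol 13 to diazoketone 8, aldehyde 10 and methanol 11 (C2–C3 and C3–O).** Both bonds at C3 are cut together. Compared with an enolate aldol of a preformed α-methoxy ketone, this removes one step and places bond formation, ether formation and both stereocentres under one chiral catalyst. The three components are achiral and each contains at most one aromatic ring. The forward reaction must capture the methanol-derived oxonium ylide (or its enol 12) with 10 before proton transfer, and must do so with enantio- and anti-selectivity. Three measures strengthen it:
- 10 is used in excess and 8 with 11 are added slowly.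
- The ortho-benzyloxy oxygen of 10 gives the acid a second binding point.
- The ortho oxygen of 8 carries a methyl group, which can neither migrate nor eliminate if it adds reversibly to the carbene.

**Diazoketone 8 back to phenol 1 and benzyl bromide 2.** The bond between the diazomethyl carbon and the acyl carbon is cut to give acid chloride 7, made from acid 6. Acid 6 is the oxidation product of aldehyde 5. The formyl–aryl bond of 5 is cut back, through chloro ether 4, to bromoarene 3, which is the benzyl ether of 1. Because 3 is symmetric, its two open ring positions are equivalent and both lie next to bromine, so the formylation has only one possible outcome and the bromine ends up at the future C8a.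

**Aldehyde 10 to catechol aldehyde 9 and benzyl bromide 2 (two O–benzyl bonds).** A double Williamson etherification with two equivalents of 2 gives ring B in one step. Benzyl is chosen so that these ethers fall in the same final operation as the O6 benzyl group.

## Roads not taken

**Alternative 1: oxidative C–H etherification.** The cut is again O1–C8a, but C8a carries hydrogen. The phenolic anti-aldol (2R,3R)-1-[2-(benzyloxy)-3-hydroxy-4-methoxyphenyl]-3-[2,3-bis(benzyloxy)-4-methoxyphenyl]-3-hydroxy-2-methoxypropan-1-one (A2) would be oxidised at its ring A phenol with the trivalent iodine reagent PhI(OAc)2 in hexafluoroisopropanol. The C2 hydroxyl would add to the para carbon and rearomatisation would give (2R,3R)-5-(benzyloxy)-2-[2,3-bis(benzyloxy)-4-methoxyphenyl]-6-hydroxy-3,7-dimethoxychroman-4-one (A1).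
- Merits: no halogen and no base, so retro-aldol cleavage and ring opening are not an issue. A1 has O6 free and O5 benzylated, so the endgame is plain hydrogenolysis. In this respect it is better than the chosen plan, which needs a selective demethylation.
- Weak points: the phenol of A2 is flanked by two alkoxy-bearing carbons, where oxidised phenols are usually captured to give quinone monoketals. The para carbon that must be attacked is ortho to the deactivating acyl group. A1 is a hydroquinone monoether and is more easily oxidised than A2. Ring B and the benzylic carbinol are also exposed to the oxidant. Ring A of A2 needs three differently substituted oxygens without the help of symmetry.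
- Comparison: A2 poses the same anti-aldol problem, so the alternative adds an oxidation risk without removing the stereochemical one. The chosen plan sets regiochemical certainty (the bromine fixes the site) and a symmetric, purchasable ring A precursor against the cleaner deprotection of Alternative 1.

**Alternative 2: carbene-catalysed benzoin closure.** The cut is C3–C4. The racemic, configurationally labile dialdehyde 3-(benzyloxy)-6-{1-[2,3-bis(benzyloxy)-4-methoxyphenyl]-2-oxoethoxy}-2,4-dimethoxybenzaldehyde (A4) would be cyclised by a chiral triazolium-derived carbene. The ring A aldehyde would act as acyl anion equivalent toward the aliphatic aldehyde while one C2 epimer is selected, giving (2R,3R)-6-(benzyloxy)-2-[2,3-bis(benzyloxy)-4-methoxyphenyl]-3-hydroxy-5,7-dimethoxychroman-4-one (A3).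
- Merits: ring closure and stereocontrol coincide, no transition metal or halide is needed, and the racemising α-centre of A4 allows a dynamic resolution. On these points it is more elegant than the chosen plan.
- Weak points: the catalyst must add to the aryl aldehyde, which is flanked by two ortho substituents, rather than to the more accessible aliphatic aldehyde. The reverse polarity would give the isomeric 4-hydroxychroman-3-one. A4 is an α-aryl-α-aryloxy acetaldehyde, prone to enolisation and elimination, and needs several steps to make. A3 carries a free C3 hydroxyl, so a base-free O-methylation of an epimerisable α-ketol must follow.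
- Comparison: the route is at least two steps longer. The chosen plan sets against it the direct delivery of the C3 methoxy group from methanol and far simpler fragments.

**Alternative 3: aryne annulation.** The cuts are O1–C8a and C4–C4a. Fluoride (CsF) would trigger 1,2-elimination of 2,3-bis(benzyloxy)-4-methoxy-6-(trimethylsilyl)phenyl trifluoromethanesulfonate (A6). The alkoxide of methyl (2R,3R)-3-[2,3-bis(benzyloxy)-4-methoxyphenyl]-3-hydroxy-2-methoxypropanoate (A7) would add at C8a, directed by the neighbouring alkoxy group, and the aryl anion at C4a would attack the ester to give (2R,3R)-5,6-bis(benzyloxy)-2-[2,3-bis(benzyloxy)-4-methoxyphenyl]-3,7-dimethoxychroman-4-one (A5).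
- Merits: two ring bonds form in one convergent step. A7 is an anti-glycolate aldol of a known, auxiliary- or catalyst-controlled kind, so its stereochemical step is better precedented than the key step chosen here. A5 needs only hydrogenolysis.
- Weak points: A6 is a pentasubstituted arene without symmetry and needs a long preparation. A secondary aliphatic alkoxide is a poorer aryne partner than a phenoxide. The aryl anion can be protonated by a second molecule of A7 before it reaches the ester, giving the uncyclised aryl ether. The alkoxide of A7 can undergo retro-aldol cleavage.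
- Comparison: the chosen plan accepts an unprecedented stereochemical step in exchange for fragments that are each one or a few conventional steps from purchasable materials, and for a ring closure that is a standard reaction class.

Key step: step 6

Remark: the sense of asymmetric induction of a binaphthyl phosphoric acid on this substrate pair cannot be predicted with confidence. The enantiomer of the acid that gives 13 is meant, and first experiments would show which it is. Compounds 1, 2, 9 and 11 are taken to be purchased.

## Route

Step 1
Reactants: 1 4-bromo-2,6-dimethoxyphenol; 2 benzyl bromide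
Product: 3 2-(benzyloxy)-5-bromo-1,3-dimethoxybenzene
Conditions: K2CO3, DMF, 60 °C
Reagents that add atoms: none
Why: Williamson ether synthesis on a phenoxide; the hindered but acidic 2,6-dimethoxyphenol should alkylate cleanly on oxygen in a dipolar aprotic solvent.

Step 2
Reactants: 3 2-(benzyloxy)-5-bromo-1,3-dimethoxybenzene
Product: 5 3-(benzyloxy)-6-bromo-2,4-dimethoxybenzaldehyde, via α-chloro ether 4 (not isolated)
Conditions: Cl2CHOMe, AgOTf, CH2Cl2, −78 to 0 °C; aq. NaHCO3
Reagents that add atoms: dichloromethyl methyl ether, COC(Cl)Cl; water, O
Why: Rieche formylation in its silver-triflate-promoted form, chosen because it runs cold and should spare the central benzyl ether. The two open positions of 3 are equivalent by symmetry and each is ortho and para to a methoxy group, so only one aldehyde can form and it has the formyl group beside bromine. Aqueous work-up hydrolyses 4 to the aldehyde.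

Step 3
Reactants: 5 3-(benzyloxy)-6-bromo-2,4-dimethoxybenzaldehyde
Product: 6 3-(benzyloxy)-6-bromo-2,4-dimethoxybenzoic acid
Conditions: NaClO2, NaH2PO4, 2-methyl-2-butene, t-BuOH/H2O, rt
Reagents that add atoms: sodium chlorite, [Na+].[O-]Cl=O
Why: Pinnick oxidation; chlorous acid oxidises hindered aromatic aldehydes without touching benzyl ethers or the aryl bromide, and the alkene scavenges hypochlorous acid before it can chlorinate the electron-rich ring.

Step 4
Reactants: 6 3-(benzyloxy)-6-bromo-2,4-dimethoxybenzoic acid
Product: 8 1-[3-(benzyloxy)-6-bromo-2,4-dimethoxyphenyl]-2-diazoethan-1-one, via acid chloride 7 (not isolated)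
Conditions: (COCl)2, cat. DMF, CH2Cl2, 0 °C to rt, evaporate; CH2N2, Et3N, Et2O/THF, 0 °C
Reagents that add atoms: diazomethane, C=[N+]=[N-]; oxalyl chloride, O=C(Cl)C(=O)Cl (its chlorine stays only in 7)
Why: Acylation of diazomethane by an aroyl chloride, the first stage of the Arndt–Eistert sequence, with triethylamine as hydrogen chloride acceptor (Newman–Beal variant). Diazomethane is small enough to reach the doubly ortho-substituted acyl carbon, and the amine should prevent conversion of 8 into a chloromethyl ketone.

Step 5
Reactants: 9 2,3-dihydroxy-4-methoxybenzaldehyde; 2 benzyl bromide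
Product: 10 2,3-bis(benzyloxy)-4-methoxybenzaldehyde
Conditions: BnBr (2.5 equiv), K2CO3, DMF, 60 °C
Reagents that add atoms: benzyl bromide (second equivalent), BrCc1ccccc1
Why: Double Williamson ether synthesis; each of the two catechol phenoxides takes one benzyl group from the excess benzyl bromide, the chelated ortho hydroxyl reacting last.

Step 6
Reactants: 8 1-[3-(benzyloxy)-6-bromo-2,4-dimethoxyphenyl]-2-diazoethan-1-one; 10 2,3-bis(benzyloxy)-4-methoxybenzaldehyde; 11 methanol
Product: 13 (2R,3R)-1-[3-(benzyloxy)-6-bromo-2,4-dimethoxyphenyl]-3-[2,3-bis(benzyloxy)-4-methoxyphenyl]-3-hydroxy-2-methoxypropan-1-one, via Z-enol 12 (not isolated)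
Conditions: Rh2(OAc)4 (2 mol %), 3,3′-bis(2,4,6-triisopropylphenyl)-1,1′-binaphthyl-2,2′-diyl hydrogen phosphate (10 mol %, its enantiomer chosen for the 2R,3R aldol), 3 Å MS, CH2Cl2, 0 °C; 8 and MeOH added slowly to 10 (2 equiv)
Reagents that add atoms: none
Why: Proposed new method: Rh2(OAc)4 expels dinitrogen from 8 to give an electrophilic acceptor-only rhodium carbene, which methanol attacks to form a protic oxonium ylide that relaxes to the (Z)-enol 12 before the 1,2-proton shift to the simple α-methoxy ketone is complete. The phosphoric acid is expected to bind 12 through its phosphoryl oxygen and the carbonyl of 10 through its acidic hydroxyl, so that C–C bond formation occurs inside one chiral hydrogen-bonded assembly and outruns proton transfer. The closest known reaction type is the three-component coupling of aryldiazoacetates, alcohols and aldehydes or imines under Rh2(OAc)4 and a chiral Brønsted acid by trapping of oxonium ylides; an acceptor-only aryl diazoketone, methanol and an electron-rich benzaldehyde have not been joined in this way. No ring is closed; the step forms the C3–O and C2–C3 bonds of the later flavanone and both stereocentres. The carbinol centre (later C2) is set by the face of 10 exposed in the acid-bound complex and the methoxy-bearing centre (later C3) by the face of 12 presented in the same complex, so both are under catalyst control. The anti relation is expected from the arrangement that keeps the aryl group of 10 away from the twisted aroyl group of 12. The step needs three-component capture to beat plain O–H insertion; this is supported by the second hydrogen-bond acceptor in 10 (its ortho-benzyloxy oxygen), by the excess of 10, by slow addition of 8 and 11, and by sieves that exclude water but not methanol. Reversible attack of the ortho-methoxy oxygen of 8 on the carbene would give a cyclic ylide whose methyl group cannot migrate or eliminate, so it should return to the productive path.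

Step 7
Reactants: 13 (2R,3R)-1-[3-(benzyloxy)-6-bromo-2,4-dimethoxyphenyl]-3-[2,3-bis(benzyloxy)-4-methoxyphenyl]-3-hydroxy-2-methoxypropan-1-one
Product: 14 (2R,3R)-6-(benzyloxy)-2-[2,3-bis(benzyloxy)-4-methoxyphenyl]-3,5,7-trimethoxychroman-4-one
Conditions: CuI (10 mol %), 1,10-phenanthroline (20 mol %), Cs2CO3, toluene, 80 °C
Reagents that add atoms: none
Why: Intramolecular Ullmann-type C–O coupling of a secondary alcohol with an aryl bromide, closing the six-membered ring C; the ortho acyl group accelerates the copper-mediated substitution. No bond at the carbinol carbon is broken, so C2 is retained, and C3 can only drift toward the more stable trans arrangement. Toluene and a sparingly soluble carbonate keep the free alkoxide concentration low.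

Step 8
Reactants: 14 (2R,3R)-6-(benzyloxy)-2-[2,3-bis(benzyloxy)-4-methoxyphenyl]-3,5,7-trimethoxychroman-4-one
Product: 15 (2R,3R)-2-(2,3-dihydroxy-4-methoxyphenyl)-5,6-dihydroxy-3,7-dimethoxychroman-4-one
Conditions: BCl3, C6HMe5, CH2Cl2, −78 to 0 °C; MeOH
Reagents that add atoms: none
Why: Lewis-acid ether cleavage; BCl3 with pentamethylbenzene as cation scavenger removes aryl benzyl ethers at low temperature, and on warming it cleaves the O5 methyl ether selectively through the six-membered chelate with the C4 carbonyl. The methyl ethers at C7 and C4′ lack such activation and the aliphatic C3 ether is a poorer leaving group, so they should persist; the acidic, non-oxidising medium protects the catechols and both stereocentres.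

## Compound list

1 | 4-bromo-2,6-dimethoxyphenol | COc1cc(Br)cc(OC)c1O | starting material
2 | benzyl bromide | BrCc1ccccc1 | starting material
3 | 2-(benzyloxy)-5-bromo-1,3-dimethoxybenzene | COc1cc(Br)cc(OC)c1OCc1ccccc1 | intermediate
4 | 2-(benzyloxy)-5-bromo-4-[chloro(methoxy)methyl]-1,3-dimethoxybenzene (racemic, not isolated) | COc1cc(Br)c(C(Cl)OC)c(OC)c1OCc1ccccc1 | intermediate
5 | 3-(benzyloxy)-6-bromo-2,4-dimethoxybenzaldehyde | COc1cc(Br)c(C=O)c(OC)c1OCc1ccccc1 | intermediate
6 | 3-(benzyloxy)-6-bromo-2,4-dimethoxybenzoic acid | COc1cc(Br)c(C(=O)O)c(OC)c1OCc1ccccc1 | intermediate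
7 | 3-(benzyloxy)-6-bromo-2,4-dimethoxybenzoyl chloride (not isolated) | COc1cc(Br)c(C(=O)Cl)c(OC)c1OCc1ccccc1 | intermediate
8 | 1-[3-(benzyloxy)-6-bromo-2,4-dimethoxyphenyl]-2-diazoethan-1-one | COc1cc(Br)c(C(=O)C=[N+]=[N-])c(OC)c1OCc1ccccc1 | intermediate
9 | 2,3-dihydroxy-4-methoxybenzaldehyde | COc1ccc(C=O)c(O)c1O | starting material
10 | 2,3-bis(benzyloxy)-4-methoxybenzaldehyde | COc1ccc(C=O)c(OCc2ccccc2)c1OCc1ccccc1 | intermediate
11 | methanol | CO | starting material
12 | (Z)-1-[3-(benzyloxy)-6-bromo-2,4-dimethoxyphenyl]-2-methoxyethen-1-ol (not isolated) | CO/C=C(\O)c1c(Br)cc(OC)c(OCc2ccccc2)c1OC | intermediate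
13 | (2R,3R)-1-[3-(benzyloxy)-6-bromo-2,4-dimethoxyphenyl]-3-[2,3-bis(benzyloxy)-4-methoxyphenyl]-3-hydroxy-2-methoxypropan-1-one | COc1ccc([C@@H](O)[C@@H](OC)C(=O)c2c(Br)cc(OC)c(OCc3ccccc3)c2OC)c(OCc2ccccc2)c1OCc1ccccc1 | intermediate
14 | (2R,3R)-6-(benzyloxy)-2-[2,3-bis(benzyloxy)-4-methoxyphenyl]-3,5,7-trimethoxychroman-4-one | COc1ccc([C@H]2Oc3cc(OC)c(OCc4ccccc4)c(OC)c3C(=O)[C@@H]2OC)c(OCc2ccccc2)c1OCc1ccccc1 | intermediate
15 | (2R,3R)-2-(2,3-dihydroxy-4-methoxyphenyl)-5,6-dihydroxy-3,7-dimethoxychroman-4-one | COc1ccc([C@H]2Oc3cc(OC)c(O)c(O)c3C(=O)[C@@H]2OC)c(O)c1O | target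

## Step count and risk

Total: 8 steps. Longest linear sequence: 7 steps (steps 1, 2, 3, 4, 6, 7, 8); step 5 is a one-step branch.

**Step 6 (key step, proposed new method).**
- Most likely failure: proton transfer within the oxonium ylide or enol outpaces capture by the aldehyde, because the trialkoxybenzaldehyde is weakly electrophilic even when acid-bound. The outcome would then be simple O–H insertion. Facial or anti selectivity may also be insufficient, and the ortho-methoxy oxygen may intercept the carbene reversibly.
- Fallback: the same two bonds are made stepwise by known chemistry, setting out from 8. Rh2(OAc)4-catalysed O–H insertion of methanol should give 1-[3-(benzyloxy)-6-bromo-2,4-dimethoxyphenyl]-2-methoxyethan-1-one F1. Enolisation with dicyclohexylboron chloride and triethylamine in ether at −78 °C should give the (E)-enol borinate [(E)-1-[3-(benzyloxy)-6-bromo-2,4-dimethoxyphenyl]-2-methoxyethenyl] dicyclohexylborinate F2. Its closed-transition-state aldol with 10, followed by buffered methanolic work-up, should give the anti aldol as a racemate. The racemate consists of 13 and its mirror image (2S,3S)-1-[3-(benzyloxy)-6-bromo-2,4-dimethoxyphenyl]-3-[2,3-bis(benzyloxy)-4-methoxyphenyl]-3-hydroxy-2-methoxypropan-1-one F3. F3 is removed by preparative chromatography on a chiral stationary phase, and the route is rejoined at 13.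

**Step 7.**
- Most likely failure: the carbonate induces retro-aldol cleavage or dehydration of the β-hydroxy ketone before the C–O bond forms. Once the flavanone exists, base-induced ring opening to the chalcone and reclosure would erode the C2 configuration.
- Fallback: the carbonyl is removed for the duration of the coupling, setting out from 13. NaBH4 in methanol/THF at 0 °C should give (2R,3R)-1-[3-(benzyloxy)-6-bromo-2,4-dimethoxyphenyl]-3-[2,3-bis(benzyloxy)-4-methoxyphenyl]-2-methoxypropane-1,3-diol F4 as a mixture of C1 epimers. Only its C3 hydroxyl can reach the bromide in a six-membered closure. The same CuI/1,10-phenanthroline/Cs2CO3 coupling at 110 °C, now with no enolisable or cleavable ketone, should give (2R,3S)-6-(benzyloxy)-2-[2,3-bis(benzyloxy)-4-methoxyphenyl]-3,5,7-trimethoxychroman-4-ol F5 as a mixture of C4 epimers. The descriptor at C3 changes only through ligand priorities. Oxidation with Dess–Martin periodinane buffered by NaHCO3 returns to the route at 14.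

**Step 8.**
- Most likely failure: the C3 methyl ether is lost through boron chelation between the C4 carbonyl and the C3 oxygen. Other possibilities are partial cleavage of the C7 or C4′ methyl ethers on warming, or Lewis-acid opening at the benzylic C2–O1 bond.
- Fallback: the two deprotections are separated, setting out from 14. Hydrogenolysis (H2, Pd/C, ethyl acetate, rt) removes the three benzyl groups under neutral conditions and should give (2R,3R)-2-(2,3-dihydroxy-4-methoxyphenyl)-6-hydroxy-3,5,7-trimethoxychroman-4-one F6. The peri methyl ether alone is then cleaved with the milder chelating Lewis acid MgI2 (as its diethyl etherate) in THF, arriving at 15.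

**Step 2.**
- Most likely failure: the central benzyl ether is lost by Lewis-acid chelation between neighbouring oxygens, or substitution is sluggish at a position flanked by bromine and methoxy.
- Fallback: the carboxyl carbon is introduced by deprotonation instead of electrophilic substitution, setting out from 3. Lithium diisopropylamide in THF at −78 °C should remove the proton between bromine and methoxy without halogen–metal exchange, giving [3-(benzyloxy)-6-bromo-2,4-dimethoxyphenyl]lithium F7. Quenching with carbon dioxide and acidifying with dilute HCl gives acid 6 directly, so aldehyde 5 and step 3 are bypassed.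

## Further compounds

F1 | step 6 | 1-[3-(benzyloxy)-6-bromo-2,4-dimethoxyphenyl]-2-methoxyethan-1-one | COCC(=O)c1c(Br)cc(OC)c(OCc2ccccc2)c1OC
F2 | step 6 | [(E)-1-[3-(benzyloxy)-6-bromo-2,4-dimethoxyphenyl]-2-methoxyethenyl] dicyclohexylborinate | CO/C=C(/OB(C1CCCCC1)C1CCCCC1)c1c(Br)cc(OC)c(OCc2ccccc2)c1OC
F3 | step 6 | (2S,3S)-1-[3-(benzyloxy)-6-bromo-2,4-dimethoxyphenyl]-3-[2,3-bis(benzyloxy)-4-methoxyphenyl]-3-hydroxy-2-methoxypropan-1-one | COc1ccc([C@H](O)[C@H](OC)C(=O)c2c(Br)cc(OC)c(OCc3ccccc3)c2OC)c(OCc2ccccc2)c1OCc1ccccc1
F4 | step 7 | (2R,3R)-1-[3-(benzyloxy)-6-bromo-2,4-dimethoxyphenyl]-3-[2,3-bis(benzyloxy)-4-methoxyphenyl]-2-methoxypropane-1,3-diol (both C1 epimers) | COc1ccc([C@@H](O)[C@@H](OC)C(O)c2c(Br)cc(OC)c(OCc3ccccc3)c2OC)c(OCc2ccccc2)c1OCc1ccccc1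
F5 | step 7 | (2R,3S)-6-(benzyloxy)-2-[2,3-bis(benzyloxy)-4-methoxyphenyl]-3,5,7-trimethoxychroman-4-ol (both C4 epimers) | COc1ccc([C@H]2Oc3cc(OC)c(OCc4ccccc4)c(OC)c3C(O)[C@@H]2OC)c(OCc2ccccc2)c1OCc1ccccc1
F6 | step 8 | (2R,3R)-2-(2,3-dihydroxy-4-methoxyphenyl)-6-hydroxy-3,5,7-trimethoxychroman-4-one | COc1ccc([C@H]2Oc3cc(OC)c(O)c(OC)c3C(=O)[C@@H]2OC)c(O)c1O
F7 | step 2 | [3-(benzyloxy)-6-bromo-2,4-dimethoxyphenyl]lithium | [Li]c1c(Br)cc(OC)c(OCc2ccccc2)c1OC
A1 | alternative 1 | (2R,3R)-5-(benzyloxy)-2-[2,3-bis(benzyloxy)-4-methoxyphenyl]-6-hydroxy-3,7-dimethoxychroman-4-one | COc1ccc([C@H]2Oc3cc(OC)c(O)c(OCc4ccccc4)c3C(=O)[C@@H]2OC)c(OCc2ccccc2)c1OCc1ccccc1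
A2 | alternative 1 | (2R,3R)-1-[2-(benzyloxy)-3-hydroxy-4-methoxyphenyl]-3-[2,3-bis(benzyloxy)-4-methoxyphenyl]-3-hydroxy-2-methoxypropan-1-one | COc1ccc([C@@H](O)[C@@H](OC)C(=O)c2ccc(OC)c(O)c2OCc2ccccc2)c(OCc2ccccc2)c1OCc1ccccc1
A3 | alternative 2 | (2R,3R)-6-(benzyloxy)-2-[2,3-bis(benzyloxy)-4-methoxyphenyl]-3-hydroxy-5,7-dimethoxychroman-4-one | COc1ccc([C@H]2Oc3cc(OC)c(OCc4ccccc4)c(OC)c3C(=O)[C@@H]2O)c(OCc2ccccc2)c1OCc1ccccc1
A4 | alternative 2 | 3-(benzyloxy)-6-{1-[2,3-bis(benzyloxy)-4-methoxyphenyl]-2-oxoethoxy}-2,4-dimethoxybenzaldehyde (racemic) | COc1ccc(C(C=O)Oc2cc(OC)c(OCc3ccccc3)c(OC)c2C=O)c(OCc2ccccc2)c1OCc1ccccc1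
A5 | alternative 3 | (2R,3R)-5,6-bis(benzyloxy)-2-[2,3-bis(benzyloxy)-4-methoxyphenyl]-3,7-dimethoxychroman-4-one | COc1ccc([C@H]2Oc3cc(OC)c(OCc4ccccc4)c(OCc4ccccc4)c3C(=O)[C@@H]2OC)c(OCc2ccccc2)c1OCc1ccccc1
A6 | alternative 3 | 2,3-bis(benzyloxy)-4-methoxy-6-(trimethylsilyl)phenyl trifluoromethanesulfonate | COc1cc([Si](C)(C)C)c(OS(=O)(=O)C(F)(F)F)c(OCc2ccccc2)c1OCc1ccccc1
A7 | alternative 3 | methyl (2R,3R)-3-[2,3-bis(benzyloxy)-4-methoxyphenyl]-3-hydroxy-2-methoxypropanoate | COc1ccc([C@@H](O)[C@@H](OC)C(=O)OC)c(OCc2ccccc2)c1OCc1ccccc1
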